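The earlier runs and the new flask are simulated with made-up constants; the scatter is artificial.

The colder zeta run, at −15 °C, left less substrate than the epsilon flask at 0 °C, 17.2% against 26.3%, and yet it gave less target, 43.6% against 54.6%. In both flasks a little initiator sets substrate and partner reacting to target, with by-product beside it.

in all of them: substrate 0.20 M; initiator 0.54 mol%
- epsilon: partner 1.5 equiv; temperature 0 °C; the very flask that is asked about, followed so far
- zeta: partner 1.5 equiv; temperature −15 °C; run made earlier
- flask: partner 1.50 equiv; temperature 0 °C; time 10 min

| run | time / min | target / % | substrate / % |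
|---|---|---|---|
| epsilon | 1.50 | 54.6 | 25.9 |
| epsilon | 3.00 | 54.2 | 26.3 |
| epsilon | 5.00 | 54.9 | 26.8 |
| epsilon | 6.00 | 54.8 | 25.7 |
| epsilon | 8.00 | 54.5 | 26.7 |
| zeta | 3.00 | 42.9 | 20.1 |
| zeta | 6.00 | 43.7 | 17.3 |
| zeta | 10.0 | 44.0 | 16.8 |
| zeta | 12.0 | 42.8 | 17.0 |
| zeta | 15.0 | 43.9 | 17.7 |

(each reading ± 0.5 percentage points)

- summer: at 10 min add partner, 100% of the amount charged, then wait 10 min
- noon: at 10 min take out 90% of the by-product then present, then wait 10 min
- midnight: at 10 min raise the temperature by 20 K, then wait 10 min
- spring: change nothing and wait 10 min more

- additions bring no volume worth counting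
- the earlier runs were read with a standard deviation of 0.5 percentage points

* target, in percent of the substrate first charged, at 10 min
* the option that brings most further target ("none" if no option brings more than 2 percentage points) (summer / noon / midnight / spring / none)
* target present, in percent of the substrate first charged, after summer
* target present, in percent of the substrate first charged, after noon

I ordered the times first. Quickest was the epsilon flask, whose target was already flat at its first reading, 1.50 min, sooner than the 10 min asked about. Next came zeta, whose substrate fell from 20.1% to 17.3% between 3.00 min and 6.00 min, a drop larger than the scatter of 0.5 points, and then lay flat. Slowest was nothing I could read: both flasks stood still with substrate present, so I put the target at 10 min at 54.6%.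

What remained to read was the split ratio, the share of charged substrate that the readings do not show, divided by the target. It was 0.350 in epsilon and 0.899 in zeta. Under kinetic control a split is set while the chains run; under thermodynamic control it is a balance that follows temperature. I reckoned on the balance. The logarithm of a balance runs straight against inverse absolute temperature, and on that scale a rise of 20 K from 0 °C is about 7/6 of the step between the runs, so the split went to 0.117. With substrate held at 26.3%, that made target 66.0%, a gain of 11 points from midnight.

The forecast differed from my reckoning here: now 54.6%, between 54.1% and 55.1%, best none, summer 54.6%, noon 54.6%, on the ground that “With the initiator dead, extra partner, by-product removal, heat and waiting all do nothing.”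

The flask gave 54.6% now, 54.7% after summer and 54.7% after noon, and the best option was midnight, with 11 points more target.

    initiator → 2 initiating radical (k = 0.145 s⁻¹, Ea = 65.0 kJ mol⁻¹)
    substrate + initiating radical → capped initiator + first chain carrier (k = 1.00 × 10⁷ M⁻¹ s⁻¹, Ea = 15.0 kJ mol⁻¹)
    partner + first chain carrier ⇌ target + second chain carrier (K = 1.20, k = 2.35 × 10⁵ M⁻¹ s⁻¹, Ea = 27.0 kJ mol⁻¹, ΔH = −42.0 kJ mol⁻¹)
    substrate + second chain carrier → by-product + first chain carrier (k = 1.70 × 10⁵ M⁻¹ s⁻¹, Ea = 26.0 kJ mol⁻¹)
    2 second chain carrier → ended chains (k = 5.00 × 10⁸ M⁻¹ s⁻¹, Ea = 9.00 kJ mol⁻¹)
    target ⇌ isomer of the product (K = 0.347, k = 0.116 s⁻¹, Ea = 65.0 kJ mol⁻¹, ΔH = −37.0 kJ mol⁻¹)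
    (constants at 0 °C)

The unread share was the isomer of the product: the split times the target gives 19.1%, and the flask held 19.0%. A reason why midnight paid was the reaction of target to isomer of the product, both ways, since a run without that reaction gained 0.01 points against 11 points. The neighbour flask with 0.14 mol% of initiator kept 51% of its substrate; the split puts its target at 36.3%, and that neighbour flask held 36.4%.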